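**Plan**

1. Atom labels (farnesane numbering): OCH2 = C1, chain olefin C2=C3(Me), C4, C5, ring CH = C6, methylene-bearing ring carbon = C7, ring CH2 = C8 and C9, carbinol = C10, CMe2 = C11. The target is the cis (6R,10S) isomer.
2. Retrosynthetic cuts, in order: the C1–O aryl ether; the exocyclic C7=CH2 (back to a C7 ketone); the ring bond C7–C6; the C6=C5 olefin that joins the C1–C5 chain; the C9–C8 bond that attaches the C8–C7 ester arm.
3. Enabling feature: the ring segment C9–C10(OH)–C11(Me2)–C6 is D-pantolactone (lactone C=O = C9, OCH2 = C6). C7 can be a ketone, so the carbocycle can close by a C7 acyl radical attacking C6 of a C6=C5 olefin that already carries the whole side chain.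
4. Forward order: pantolactone → two-carbon ester arm on C9 → C6 aldehyde → Wittig union with the C1–C5 ylide → selenoester → the only ring closure → methylenation → desilylation → coumarin ether last.
5. Stereochemistry: C10 comes from D-pantolactone and its C–O bond is never broken. C6 is set against C10 in the cyclisation and by equilibration α to the C7 ketone (diequatorial, cis). E-C2=C3 comes from syn-carboalumination.

Key step: step 15

Remark: TBS = tert-butyldimethylsilyl, TBDPS = tert-butyldiphenylsilyl. The descriptor at C10 changes from R (1–3) to S (4 onward) only because the CIP priorities of its neighbours change.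

**Route**

Step 1
Reactants: 1 D-(−)-pantolactone
Product: 2 (3R)-3-(TBSO)-4,4-dimethyloxolan-2-one
Conditions: TBSCl, imidazole, DMF, rt
Reagents that add atoms: tert-butyldimethylsilyl chloride, CC(C)(C)[Si](C)(C)Cl
Why: Imidazole-promoted silylation of the secondary hydroxyl masks the C10 oxygen from the start, so the later C7 acid never faces a free γ-hydroxyl, and leaves the chiral-pool centre untouched.

Step 2
Reactants: 2 (3R)-3-(TBSO)-4,4-dimethyloxolan-2-one
Product: 3 (3R)-3-(TBSO)-4,4-dimethyloxolan-2-ol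
Conditions: DIBAL-H, CH2Cl2, −78 °C; Rochelle salt work-up
Reagents that add atoms: none
Why: DIBAL-H half-reduction of a lactone stops at the aluminium lactolate at −78 °C and gives the lactol (anomer mixture) on work-up.

Step 3
Reactants: 3 (3R)-3-(TBSO)-4,4-dimethyloxolan-2-ol
Product: 4 ethyl (2E,4S)-4-(TBSO)-6-hydroxy-5,5-dimethylhex-2-enoate
Conditions: Ph3P=CHCO2Et, PhCO2H (cat.), toluene, 80 °C
Reagents that add atoms: ethyl (triphenylphosphoranylidene)acetate, CCOC(=O)C=P(c1ccccc1)(c1ccccc1)c1ccccc1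
Why: Wittig olefination of the lactol through its open-chain hydroxy aldehyde with a stabilised ylide attaches C8 and C7 to C9 as the (E)-enoate, the ylide being too weak a base to epimerise C10.

Step 4
Reactants: 4 ethyl (2E,4S)-4-(TBSO)-6-hydroxy-5,5-dimethylhex-2-enoate
Product: 5 ethyl (4S)-4-(TBSO)-6-hydroxy-5,5-dimethylhexanoate
Conditions: H2 (1 atm), 10% Pd/C, EtOAc, rt
Reagents that add atoms: none
Why: Catalytic hydrogenation saturates the conjugated C9=C8 bond while no other olefin is yet present; silyl ether and ester are inert.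

Step 5
Reactants: 5 ethyl (4S)-4-(TBSO)-6-hydroxy-5,5-dimethylhexanoate
Product: 6 ethyl (4S)-4-(TBSO)-5,5-dimethyl-6-oxohexanoate
Conditions: (COCl)2, DMSO, CH2Cl2, −78 °C; Et3N, −78 → 0 °C
Reagents that add atoms: none
Why: Swern oxidation of the neopentyl primary alcohol gives the C6 aldehyde, which has no α-hydrogen and so can neither enolise nor eliminate the β-silyloxy group.

Step 6
Reactants: 7 but-3-yn-1-ol
Product: 8 (but-3-yn-1-yloxy)(tert-butyl)dimethylsilane
Conditions: TBSCl, imidazole, CH2Cl2, rt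
Reagents that add atoms: tert-butyldimethylsilyl chloride, CC(C)(C)[Si](C)(C)Cl
Why: Routine silylation of the primary alcohol protects the future C5 oxygen for the organoaluminium step.

Step 7
Reactants: 8 (but-3-yn-1-yloxy)(tert-butyl)dimethylsilane
Product: 11 (2E)-5-(TBSO)-3-methylpent-2-en-1-ol, via alkenyldimethylalane 9 (not isolated), via lithium alkenylalanate 10 (not isolated)
Conditions: Me3Al, Cp2ZrCl2 (cat.), CH2Cl2, 0 °C → rt; then n-BuLi, THF–hexane, −78 °C; (CH2O)n, −78 °C → rt
Reagents that add atoms: trimethylaluminium, C[Al](C)C; formaldehyde (from paraformaldehyde), C=O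
Why: Zirconium-catalysed syn-carboalumination (Negishi) puts methyl on the internal and aluminium on the terminal alkyne carbon, and the alanate adds to formaldehyde with retention, which fixes the E-C2=C3 geometry.

Step 8
Reactants: 11 (2E)-5-(TBSO)-3-methylpent-2-en-1-ol
Product: 12 (2E)-5-(TBSO)-1-(TBDPSO)-3-methylpent-2-ene
Conditions: TBDPSCl, imidazole, CH2Cl2, rt
Reagents that add atoms: tert-butyldiphenylsilyl chloride, CC(C)(C)[Si](Cl)(c1ccccc1)c1ccccc1
Why: Silylation of the allylic C1 hydroxyl with the more acid-stable TBDPS group makes the two chain termini distinguishable.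

Step 9
Reactants: 12 (2E)-5-(TBSO)-1-(TBDPSO)-3-methylpent-2-ene
Product: 13 (3E)-5-(TBDPSO)-3-methylpent-3-en-1-ol
Conditions: PPTS (cat.), EtOH, 40 °C
Reagents that add atoms: none
Why: Mild acid-catalysed ethanolysis cleaves the primary TBS ether far faster than the bulkier TBDPS ether.

Step 10
Reactants: 13 (3E)-5-(TBDPSO)-3-methylpent-3-en-1-ol
Product: 14 tert-butyl{[(2E)-5-iodo-3-methylpent-2-en-1-yl]oxy}diphenylsilane
Conditions: I2, PPh3, imidazole, CH2Cl2, 0 °C → rt
Reagents that add atoms: iodine, II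
Why: Appel-type iodination converts the primary alcohol by SN2 displacement of its alkoxyphosphonium ion without touching the allylic silyl ether or the olefin.

Step 11
Reactants: 14 tert-butyl{[(2E)-5-iodo-3-methylpent-2-en-1-yl]oxy}diphenylsilane
Product: 15 {(3E)-5-(TBDPSO)-3-methylpent-3-en-1-yl}triphenylphosphonium iodide
Conditions: PPh3, MeCN, reflux
Reagents that add atoms: triphenylphosphine, c1ccc(cc1)P(c1ccccc1)c1ccccc1
Why: SN2 quaternisation of triphenylphosphine by the unhindered primary iodide gives the Wittig salt of the C1–C5 unit.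

Step 12
Reactants: 15 {(3E)-5-(TBDPSO)-3-methylpent-3-en-1-yl}triphenylphosphonium iodide; 6 ethyl (4S)-4-(TBSO)-5,5-dimethyl-6-oxohexanoate
Product: 17 ethyl (4S,6Z,9E)-4-(TBSO)-11-(TBDPSO)-5,5,9-trimethylundeca-6,9-dienoate, via phosphorus ylide 16 (not isolated)
Conditions: NaHMDS, THF, −78 → 0 °C; then 6, −78 °C → rt
Reagents that add atoms: none
Why: Salt-free Wittig olefination of the non-enolisable aldehyde with the unstabilised ylide forms C6=C5 (mainly Z, a geometry erased in step 15), the aldehyde reacting far faster than the ester at low temperature.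

Step 13
Reactants: 17 ethyl (4S,6Z,9E)-4-(TBSO)-11-(TBDPSO)-5,5,9-trimethylundeca-6,9-dienoate
Product: 18 (4S,6Z,9E)-4-(TBSO)-11-(TBDPSO)-5,5,9-trimethylundeca-6,9-dienoic acid
Conditions: LiOH, THF–MeOH–H2O, rt; then dilute HCl to pH 4, 0 °C
Reagents that add atoms: lithium hydroxide, [Li+].[OH-]
Why: Saponification of the unhindered ethyl ester frees the C7 acid; both silyl ethers tolerate aqueous LiOH, and lactonisation is impossible because O10 is silylated.

Step 14
Reactants: 18 (4S,6Z,9E)-4-(TBSO)-11-(TBDPSO)-5,5,9-trimethylundeca-6,9-dienoic acid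
Product: 19 Se-phenyl (4S,6Z,9E)-4-(TBSO)-11-(TBDPSO)-5,5,9-trimethylundeca-6,9-dieneselenoate
Conditions: (PhSe)2, n-Bu3P, CH2Cl2, rt
Reagents that add atoms: diphenyl diselenide, c1ccc(cc1)[Se][Se]c1ccccc1
Why: Phosphine-mediated selenoesterification (acyloxyphosphonium ion captured by phenylselenolate) gives the acyl radical precursor under neutral conditions.

Step 15
Reactants: 19 Se-phenyl (4S,6Z,9E)-4-(TBSO)-11-(TBDPSO)-5,5,9-trimethylundeca-6,9-dieneselenoate
Product: 21 (2S,4S)-4-(TBSO)-2-[(3E)-5-(TBDPSO)-3-methylpent-3-en-1-yl]-3,3-dimethylcyclohexan-1-one, via trans-ketone 20 (not isolated)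
Conditions: Bu3SnH (slow addition), AIBN (cat.), benzene (0.01 M), 80 °C; then K2CO3 (cat.), MeOH–THF, rt
Reagents that add atoms: none
Why: Bu3Sn• removes the PhSe group of 19 and the resulting C7 acyl radical adds to C6 of the C6=C5 olefin, after which the secondary C5 radical takes hydrogen from the stannane and carries the chain. The closest known reaction type is the stannane-mediated cyclisation of acyl radicals from phenyl selenoesters onto unactivated alkenes. The cyclohexanone (C7, C8, C9, C10, C11, C6) closes 6-exo-trig through a chair-like transition state that the C11 gem-dimethyl group pre-organises. The new centre C6 is controlled by C10: with the silyloxy group equatorial the side chain is expected to take the equatorial position as well, and the carbonate treatment equilibrates C6 α to the ketone so that trans epimer 20 should drain into cis 21, whatever the olefin geometry or face of attack. The step needs 6-exo closure to beat 7-endo attack at C5, premature reduction and ring enlargement of the adduct radical; the substituent on the distal carbon C5, high dilution and slow stannane addition are relied on for this.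

Step 16
Reactants: 21 (2S,4S)-4-(TBSO)-2-[(3E)-5-(TBDPSO)-3-methylpent-3-en-1-yl]-3,3-dimethylcyclohexan-1-one
Product: 22 tert-butyl{[(1S,3R)-3-[(3E)-5-(TBDPSO)-3-methylpent-3-en-1-yl]-2,2-dimethyl-4-methylidenecyclohexyl]oxy}dimethylsilane
Conditions: Zn, CH2Br2, TiCl4 (pre-formed reagent), THF–CH2Cl2, 0 °C → rt
Reagents that add atoms: dibromomethane, BrCBr
Why: Takai–Lombardo methylenation is non-basic and suits hindered, epimerisable ketones, so C7=O becomes C7=CH2 without disturbing C6.

Step 17
Reactants: 22 tert-butyl{[(1S,3R)-3-[(3E)-5-(TBDPSO)-3-methylpent-3-en-1-yl]-2,2-dimethyl-4-methylidenecyclohexyl]oxy}dimethylsilane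
Product: 23 (1S,3R)-3-[(3E)-5-hydroxy-3-methylpent-3-en-1-yl]-2,2-dimethyl-4-methylidenecyclohexan-1-ol
Conditions: TBAF, THF, rt → 50 °C
Reagents that add atoms: none
Why: Fluoride-induced desilylation removes both silyl ethers from a substrate that has no base-sensitive group.

Step 18
Reactants: 23 (1S,3R)-3-[(3E)-5-hydroxy-3-methylpent-3-en-1-yl]-2,2-dimethyl-4-methylidenecyclohexan-1-ol; 24 4-hydroxy-5-methyl-2H-chromen-2-one
Product: 25 4-{[(2E)-5-[(1R,3S)-3-hydroxy-2,2-dimethyl-6-methylidenecyclohexyl]-3-methylpent-2-en-1-yl]oxy}-5-methyl-2H-chromen-2-one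
Conditions: PPh3, DIAD, THF, 0 °C → rt
Reagents that add atoms: none
Why: Mitsunobu etherification activates only the primary allylic hydroxyl (the C10 hydroxyl next to the quaternary carbon is too hindered) and the acidic 4-hydroxycoumarin is alkylated on oxygen by SN2 at C1, so no stereocentre is touched.

**Compound list**

1 | D-(−)-pantolactone, (3R)-3-hydroxy-4,4-dimethyloxolan-2-one | CC1(C)COC(=O)[C@@H]1O | starting material
2 | (3R)-3-[(tert-butyldimethylsilyl)oxy]-4,4-dimethyloxolan-2-one | CC1(C)COC(=O)[C@@H]1O[Si](C)(C)C(C)(C)C | intermediate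
3 | (3R)-3-[(tert-butyldimethylsilyl)oxy]-4,4-dimethyloxolan-2-ol (both anomers) | CC1(C)COC(O)[C@@H]1O[Si](C)(C)C(C)(C)C | intermediate
4 | ethyl (2E,4S)-4-[(tert-butyldimethylsilyl)oxy]-6-hydroxy-5,5-dimethylhex-2-enoate | CCOC(=O)/C=C/[C@H](O[Si](C)(C)C(C)(C)C)C(C)(C)CO | intermediate
5 | ethyl (4S)-4-[(tert-butyldimethylsilyl)oxy]-6-hydroxy-5,5-dimethylhexanoate | CCOC(=O)CC[C@H](O[Si](C)(C)C(C)(C)C)C(C)(C)CO | intermediate
6 | ethyl (4S)-4-[(tert-butyldimethylsilyl)oxy]-5,5-dimethyl-6-oxohexanoate | CCOC(=O)CC[C@H](O[Si](C)(C)C(C)(C)C)C(C)(C)C=O | intermediate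
7 | but-3-yn-1-ol | C#CCCO | starting material
8 | (but-3-yn-1-yloxy)(tert-butyl)dimethylsilane | C#CCCO[Si](C)(C)C(C)(C)C | intermediate
9 | {(1E)-4-[(tert-butyldimethylsilyl)oxy]-2-methylbut-1-en-1-yl}dimethylalane | C[Al](C)/C=C(\C)CCO[Si](C)(C)C(C)(C)C | intermediate (not isolated)
10 | lithium butyl{(1E)-4-[(tert-butyldimethylsilyl)oxy]-2-methylbut-1-en-1-yl}dimethylaluminate | [Li+].CCCC[Al-](C)(C)/C=C(\C)CCO[Si](C)(C)C(C)(C)C | intermediate (not isolated)
11 | (2E)-5-[(tert-butyldimethylsilyl)oxy]-3-methylpent-2-en-1-ol | CC(C)(C)[Si](C)(C)OCC/C(C)=C/CO | intermediate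
12 | (2E)-5-[(tert-butyldimethylsilyl)oxy]-1-[(tert-butyldiphenylsilyl)oxy]-3-methylpent-2-ene | CC(C)(C)[Si](C)(C)OCC/C(C)=C/CO[Si](c1ccccc1)(c1ccccc1)C(C)(C)C | intermediate
13 | (3E)-5-[(tert-butyldiphenylsilyl)oxy]-3-methylpent-3-en-1-ol | OCC/C(C)=C/CO[Si](c1ccccc1)(c1ccccc1)C(C)(C)C | intermediate
14 | tert-butyl{[(2E)-5-iodo-3-methylpent-2-en-1-yl]oxy}diphenylsilane | ICC/C(C)=C/CO[Si](c1ccccc1)(c1ccccc1)C(C)(C)C | intermediate
15 | {(3E)-5-[(tert-butyldiphenylsilyl)oxy]-3-methylpent-3-en-1-yl}triphenylphosphonium iodide | [I-].c1ccc(cc1)[P+](c1ccccc1)(c1ccccc1)CC/C(C)=C/CO[Si](c1ccccc1)(c1ccccc1)C(C)(C)C | intermediate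
16 | {(3E)-5-[(tert-butyldiphenylsilyl)oxy]-3-methylpent-3-en-1-ylidene}triphenylphosphorane | c1ccc(cc1)P(c1ccccc1)(c1ccccc1)=CC/C(C)=C/CO[Si](c1ccccc1)(c1ccccc1)C(C)(C)C | intermediate (not isolated)
17 | ethyl (4S,6Z,9E)-4-[(tert-butyldimethylsilyl)oxy]-11-[(tert-butyldiphenylsilyl)oxy]-5,5,9-trimethylundeca-6,9-dienoate | CCOC(=O)CC[C@H](O[Si](C)(C)C(C)(C)C)C(C)(C)/C=C\C/C(C)=C/CO[Si](c1ccccc1)(c1ccccc1)C(C)(C)C | intermediate
18 | (4S,6Z,9E)-4-[(tert-butyldimethylsilyl)oxy]-11-[(tert-butyldiphenylsilyl)oxy]-5,5,9-trimethylundeca-6,9-dienoic acid | OC(=O)CC[C@H](O[Si](C)(C)C(C)(C)C)C(C)(C)/C=C\C/C(C)=C/CO[Si](c1ccccc1)(c1ccccc1)C(C)(C)C | intermediate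
19 | Se-phenyl (4S,6Z,9E)-4-[(tert-butyldimethylsilyl)oxy]-11-[(tert-butyldiphenylsilyl)oxy]-5,5,9-trimethylundeca-6,9-dieneselenoate | O=C([Se]c1ccccc1)CC[C@H](O[Si](C)(C)C(C)(C)C)C(C)(C)/C=C\C/C(C)=C/CO[Si](c1ccccc1)(c1ccccc1)C(C)(C)C | intermediate (key-step precursor)
20 | (2R,4S)-4-[(tert-butyldimethylsilyl)oxy]-2-{(3E)-5-[(tert-butyldiphenylsilyl)oxy]-3-methylpent-3-en-1-yl}-3,3-dimethylcyclohexan-1-one (trans) | O=C1CC[C@H](O[Si](C)(C)C(C)(C)C)C(C)(C)[C@H]1CC/C(C)=C/CO[Si](c1ccccc1)(c1ccccc1)C(C)(C)C | intermediate (not isolated)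
21 | (2S,4S)-4-[(tert-butyldimethylsilyl)oxy]-2-{(3E)-5-[(tert-butyldiphenylsilyl)oxy]-3-methylpent-3-en-1-yl}-3,3-dimethylcyclohexan-1-one (cis) | O=C1CC[C@H](O[Si](C)(C)C(C)(C)C)C(C)(C)[C@@H]1CC/C(C)=C/CO[Si](c1ccccc1)(c1ccccc1)C(C)(C)C | intermediate (key-step product)
22 | tert-butyl{[(1S,3R)-3-{(3E)-5-[(tert-butyldiphenylsilyl)oxy]-3-methylpent-3-en-1-yl}-2,2-dimethyl-4-methylidenecyclohexyl]oxy}dimethylsilane | C=C1CC[C@H](O[Si](C)(C)C(C)(C)C)C(C)(C)[C@@H]1CC/C(C)=C/CO[Si](c1ccccc1)(c1ccccc1)C(C)(C)C | intermediate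
23 | (1S,3R)-3-[(3E)-5-hydroxy-3-methylpent-3-en-1-yl]-2,2-dimethyl-4-methylidenecyclohexan-1-ol | C=C1CC[C@H](O)C(C)(C)[C@@H]1CC/C(C)=C/CO | intermediate
24 | 4-hydroxy-5-methyl-2H-chromen-2-one | Cc1cccc2oc(=O)cc(O)c12 | starting material
25 | 4-{[(2E)-5-[(1R,3S)-3-hydroxy-2,2-dimethyl-6-methylidenecyclohexyl]-3-methylpent-2-en-1-yl]oxy}-5-methyl-2H-chromen-2-one (CNP0172901.1) | C=C1CC[C@H](O)C(C)(C)[C@@H]1CC/C(C)=C/COc1cc(=O)oc2cccc(C)c12 | target

**Step count and risks**

Total step count: 18 (12 on the line from 1, 6 for the phosphonium salt 15).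
Longest linear sequence: 13 steps (7 → 25, steps 6–18); from 1 it is 12 steps.

Steps most likely to fail:

1. Step 15. What may go wrong: hydrogen transfer from the stannane to the acyl radical before it closes; attack at C5 (7-endo) or ring enlargement by re-addition of the C5 radical to the new carbonyl; and an equilibrium at C6 that leaves much of the trans epimer (the diequatorial preference is expected to be modest, so trans material would be separated and re-equilibrated). Fallback, setting out from acid 18 and returning at ketone 21: a hydride-free group-transfer cyclisation. Acid 18 is turned with oxalyl chloride and catalytic DMF (pyridine buffer) into the acid chloride F1 and then with potassium O-ethyl xanthate into the S-acyl xanthate F2. Visible-light irradiation in refluxing benzene lets the acyl radical cyclise and be capped by xanthate transfer, giving the cyclised secondary xanthate F3. Its C–S bond is then reduced (Bu3SnH, AIBN) and the epimers are equilibrated with K2CO3 in MeOH to give 21.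

2. Step 3. What may go wrong: slow opening of the hindered lactol, and conjugate addition of the freed primary hydroxyl to the new enoate (closure to a tetrahydrofuran) or silyl migration under the warm ylide conditions. Fallback, setting out from lactol 3 and returning at enoate 4: methylenation of 3 with Ph3P=CH2 gives the hydroxy alkene F4. Cross-metathesis of F4 with ethyl acrylate (Hoveyda–Grubbs II catalyst, CH2Cl2, 40 °C) builds the same enoate 4 under neutral conditions, and it is hydrogenated at once as in step 4.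

3. Step 18. What may go wrong: alkylation of the ambident coumarin at C3 or at the lactone carbonyl oxygen instead of O4 (the peri methyl group crowds O4), and allylic transposition. Fallback, setting out from coumarin 24 and returning at target 25: the polarity of the ether formation is reversed. Coumarin 24 is converted with POCl3 into 4-chloro-5-methylcoumarin F5. The sodium alkoxide of the primary hydroxyl of diol 23 (NaH, 1 equiv, THF, 0 °C) then displaces chloride by addition–elimination at C4, which can only give the 4-O ether 25.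

Further compounds
F1 | step 15 | (4S,6Z,9E)-4-[(tert-butyldimethylsilyl)oxy]-11-[(tert-butyldiphenylsilyl)oxy]-5,5,9-trimethylundeca-6,9-dienoyl chloride | ClC(=O)CC[C@H](O[Si](C)(C)C(C)(C)C)C(C)(C)/C=C\C/C(C)=C/CO[Si](c1ccccc1)(c1ccccc1)C(C)(C)C
F2 | step 15 | O-ethyl S-{(4S,6Z,9E)-4-[(tert-butyldimethylsilyl)oxy]-11-[(tert-butyldiphenylsilyl)oxy]-5,5,9-trimethylundeca-6,9-dienoyl} carbonodithioate | CCOC(=S)SC(=O)CC[C@H](O[Si](C)(C)C(C)(C)C)C(C)(C)/C=C\C/C(C)=C/CO[Si](c1ccccc1)(c1ccccc1)C(C)(C)C
F3 | step 15 | O-ethyl S-{(3E)-1-[(3S)-3-[(tert-butyldimethylsilyl)oxy]-2,2-dimethyl-6-oxocyclohexyl]-5-[(tert-butyldiphenylsilyl)oxy]-3-methylpent-3-en-2-yl} carbonodithioate (epimers at the ring CH and the xanthate carbon) | CCOC(=S)SC(C/C(C)=C/CO[Si](c1ccccc1)(c1ccccc1)C(C)(C)C)C1C(=O)CC[C@H](O[Si](C)(C)C(C)(C)C)C1(C)C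
F4 | step 3 | (3S)-3-[(tert-butyldimethylsilyl)oxy]-2,2-dimethylpent-4-en-1-ol | C=C[C@H](O[Si](C)(C)C(C)(C)C)C(C)(C)CO
F5 | step 18 | 4-chloro-5-methyl-2H-chromen-2-one | Cc1cccc2oc(=O)cc(Cl)c12
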